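## Structural features

Dihydroptychantol A (20) is a macrocyclic bis(bibenzyl) with four benzene rings. Rings A and B are joined by one CH2CH2 bridge (ring A C3 to ring B C1) and rings C and D by a second one (ring C C4 to ring D C1). Two diaryl ether oxygens (ring A C4 to ring D C3, ring B C3 to ring C C1) complete an 18-membered ring that holds two atoms of ring A, three of ring B, four of ring C and three of ring D. There is no stereogenic centre, so no relative configuration between neighbouring centres has to be set. The fragile groups are the two free phenols (ring A C1, ring B C4), the ring B one being part of an oxidation-prone catechol monoether; both are carried as ethers to the last step. In the intermediates the ring C bromide forbids palladium-catalysed hydrogenation once it is present. The real difficulty lies in the two diaryl ethers and the macrocyclization: the ring A ether is flanked by the ortho CH2CH2 chain and has no activating group for SNAr. The key step uses the pattern of ring A, a 4-aryloxy-3-alkylphenol: C3 and C4 are the carbonyl and alpha carbons of an aryloxymethyl ketone, and C5, C6, C1 (with its oxygen) and C2 map onto a four-carbon beta-methoxy enone. The hindered ether can therefore be made as a simple phenol O-alkylation before ring A exists.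

## Logic of the disconnections

20 to 19. The two O–CH3 bonds (ring A C1, ring B C4) are cut last. Methyl ethers survive every earlier condition and one reagent removes both. The demand is that the cleavage leaves both diaryl ether bonds intact.

19 to 18. The macrocycle is opened at the bond between the ring B C3 oxygen and ring C C1. This is the less hindered of the two diaryl ethers and its electrophilic partner is a para-substituted aryl bromide. The cut turns the 18-membered ring into a linear chain of four arenes. The forward step is an intramolecular copper-mediated etherification at high dilution, which requires that the ring B hydroxyl be the only free phenol.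

18 to 17 to 16. The O–isopropyl bond on ring B is restored and the O–CH3 bond on ring A is removed. The ring A phenol arrives free from the annulation and must be masked, while the ring B oxygen must be unmasked. The forward steps need a reagent that cleaves a secondary alkyl aryl ether beside two methyl ethers.

16 to 12 and 13. Ring A is cut at C4–C5 and C2–C3. This removes a whole benzene ring and leaves an open-chain ketone that already carries the ring D oxygen on its alpha carbon, plus a purchasable four-carbon enone. The forward step must enolize 12 on the aryloxy side and must close the ring from the methyl group of the enone-derived ketone.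

12 to 5 and 11. The bond between the ring D oxygen and the CH2 alpha to the ketone is cut. This splits the molecule into two fragments of similar size and reduces the hindered ether problem to an SN2 reaction at a primary, carbonyl-activated carbon. The demand is clean O-alkylation without self-condensation of the chloroketone.

11 to 9. The bond between the carbonyl carbon and the CH2Cl carbon is cut. A one-carbon chloromethyl nucleophile adding to an N-methoxy-N-methylamide gives the halomethyl ketone without diazomethane. The forward step needs a tetrahedral adduct that holds until the quench.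

9 to 8 to 7 to 6. The alpha–beta C–C bond of the side chain is traced back to a C=C bond and then cut by an olefination that installs the amide directly; the O–isopropyl bond is cut last. This reaches 6 in three operations, and hydrogenation is allowed here because the fragment has no halogen.

5 to 4 to 1 and 2. The ring C–ring D bridge is traced back to a stilbene C=C bond and cut into a benzylic ylide and an aldehyde. Both halves are commercial, and the phenol needs no protection. The reduction must be metal-free so that the C–Br bond survives.

## Other disconnections considered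

Alternative 1: The cut is the CH2–CH2 bond of the ring C–ring D bridge, traced back to macrocyclic stilbene A1 and then to the 19-membered dibenzyl sulfone A2. In the forward key step, KOH on alumina with CBr2F2 in t-BuOH would halogenate one sulfone alpha carbon. 1,3-Closure and loss of the sulfur bridge as sulfur dioxide would then contract the ring to A1, and hydrogenation of A1 would give 19.
- In its favour: the ring is closed at sulfur by benzylic alkylation, one of the more dependable macrocyclizations, and the 19-membered ring is less strained. The geometry of A1 does not matter because the double bond is hydrogenated.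
- Against it: both diaryl ethers, including the hindered ring A one, must be made by intermolecular SNAr or Ullmann couplings, which need activating groups and their later adjustment. The two-carbon bridge costs four operations (ring closure at sulfur, oxidation, contraction, hydrogenation) against two in the chosen plan. CBr2F2 is a restricted ozone-depleting halon.
- Comparison: on the reliability of ring closure this alternative is probably the better of the two. On mechanism the two are equal in raising no stereochemical issue. On structure the chosen plan is stronger, because it avoids any coupling at the hindered ring A position. On step economy the alternative is expected to be several steps longer, and it joins the chosen route only at 19.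

Alternative 2: The cut is the benzylic C–C bond of the ring A–ring B bridge. In the forward key step, fluoride would remove the silyl group of seco compound A4 and the phenoxide would expel acetate to give para-quinone methide A5. The nitronate of the ring A nitromethyl group would add to its exocyclic carbon and close the ring to racemic nitro macrocycle A3.
- In its favour: the macrocycle is closed by C–C bond formation at room temperature, driven by rearomatization of ring B, and the ring B phenol emerges free.
- Against it: A3 contains a stereocentre and a nitro group that the target lacks, so a radical denitration must follow. Three extra handles (nitromethyl, acetoxymethyl, silyl ether) must be built into A4. A5 can oligomerize or be trapped by fluoride, acetate or water at the dilution needed. Both diaryl ethers again come from intermolecular couplings.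
- Comparison: on mildness of the ring closure this alternative is the better one. On structure the chosen plan is simpler, since it never creates a stereocentre or a group that must be erased. On step economy the alternative is expected to be longer.

Alternative 3: The cut is the same ring B oxygen–ring C bond that the chosen plan closes last, but formed oxidatively from bis-phenol A7. In the forward key step, Tl(NO3)3 (trivalent thallium) would oxidize the dibromophenol of ring B by two electrons. The ring C phenol oxygen would add at a bromine-bearing ortho carbon, and zinc in acetic acid would remove that bromine to give halogenated macrocycle A6.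
- In its favour: the closure runs at or below room temperature and follows the presumed biogenesis. The halogens direct which phenol is oxidized and where it is attacked.
- Against it: a stoichiometric, acutely toxic thallium salt is needed. Four halogens must be installed and three removed afterwards by hydrogenolysis. Oxidized phenols tend to give side products by solvent capture or C–C coupling. A7 still contains the hindered ring A ether.
- Comparison: the alternative is equal to the chosen plan in the bond formed and in the strain of the ring closure, and it is the better one in reaction temperature. The chosen plan is better on reagent hazard, on atom economy and on step count, because it needs no blocking halogens.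

Key step: step 8

Assumption: salt 1 is taken as a catalogue reagent, and stilbene 4 is carried on as an E/Z mixture because both isomers give 5.

## Route

Step 1
Reactants: 1 (4-bromobenzyl)triphenylphosphonium bromide; 2 3-hydroxybenzaldehyde
Product: 4 3-[2-(4-bromophenyl)ethenyl]phenol (E/Z mixture), via phosphonium ylide 3 (not isolated)
Conditions: KOtBu (2.2 equiv), THF, 0 °C to rt; then aq. HCl
Reagents that add atoms: none
Why: Wittig olefination: the semistabilized benzylic ylide 3 adds to the aldehyde of 2, which is present as its phenoxide; the meta phenoxide is not conjugated to the formyl group, and the E/Z ratio is irrelevant because step 2 removes the double bond.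

Step 2
Reactants: 4 3-[2-(4-bromophenyl)ethenyl]phenol
Product: 5 3-[2-(4-bromophenyl)ethyl]phenol
Conditions: TsNHNH2, NaOAc, THF/H2O, reflux
Reagents that add atoms: none
Why: Diimide reduction: HN=NH released from the sulfonyl hydrazide transfers two hydrogens to the stilbene C=C in a concerted, metal-free syn addition, so the aryl C–Br bond, which Pd/C and H2 would hydrogenolyse, should be untouched.

Step 3
Reactants: 6 isovanillin (3-hydroxy-4-methoxybenzaldehyde)
Product: 7 4-methoxy-3-(propan-2-yloxy)benzaldehyde
Conditions: 2-bromopropane, K2CO3, DMF, 70 °C
Reagents that add atoms: 2-bromopropane, CC(C)Br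
Why: Williamson ether synthesis on the phenoxide of 6; the isopropyl ether withstands base, hydrogenation and organolithium reagents and can later be cleaved beside methyl ethers.

Step 4
Reactants: 7 4-methoxy-3-(propan-2-yloxy)benzaldehyde
Product: 8 (E)-N-methoxy-3-[4-methoxy-3-(propan-2-yloxy)phenyl]-N-methylprop-2-enamide
Conditions: (EtO)2P(O)CH2C(O)N(OMe)Me, NaH, THF, 0 °C to rt
Reagents that add atoms: diethyl {2-[methoxy(methyl)amino]-2-oxoethyl}phosphonate, CCOP(=O)(OCC)CC(=O)N(C)OC
Why: Horner–Wadsworth–Emmons olefination with a stabilized amide phosphonate should give the E-alkene and installs the N-methoxy-N-methylamide directly, which saves a separate acid-to-amide step.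

Step 5
Reactants: 8 (E)-N-methoxy-3-[4-methoxy-3-(propan-2-yloxy)phenyl]-N-methylprop-2-enamide
Product: 9 N-methoxy-3-[4-methoxy-3-(propan-2-yloxy)phenyl]-N-methylpropanamide
Conditions: H2 (1 atm), 10% Pd/C, EtOAc, rt
Reagents that add atoms: none
Why: Heterogeneous catalytic hydrogenation of the conjugated C=C; at 1 atm and rt the aryl ethers and the amide N–O bond are expected to remain, and this fragment carries no halogen.

Step 6
Reactants: 9 N-methoxy-3-[4-methoxy-3-(propan-2-yloxy)phenyl]-N-methylpropanamide
Product: 11 1-chloro-4-[4-methoxy-3-(propan-2-yloxy)phenyl]butan-2-one, via tetrahedral lithium alkoxide 10 (not isolated)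
Conditions: ICH2Cl, MeLi·LiBr, THF, −78 °C; then 1 M HCl
Reagents that add atoms: chloroiodomethane, ClCI
Why: Chloromethyllithium, formed in the flask by iodine–lithium exchange, adds once to the N-methoxy-N-methylamide (ketone synthesis of this amide class); the chelated adduct 10 holds at −78 °C and releases the chloromethyl ketone only on quench, which blocks over-addition and avoids diazomethane.

Step 7
Reactants: 5 3-[2-(4-bromophenyl)ethyl]phenol; 11 1-chloro-4-[4-methoxy-3-(propan-2-yloxy)phenyl]butan-2-one
Product: 12 1-{3-[2-(4-bromophenyl)ethyl]phenoxy}-4-[4-methoxy-3-(propan-2-yloxy)phenyl]butan-2-one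
Conditions: K2CO3, KI (cat.), acetone, reflux
Reagents that add atoms: none
Why: Williamson O-alkylation of a phenoxide by an alpha-chloroketone (SN2 at a carbonyl-activated primary carbon, helped by Finkelstein exchange with iodide); the future hindered ring A–ring D ether is thus made as an unhindered alkylation.

Step 8
Reactants: 12 1-{3-[2-(4-bromophenyl)ethyl]phenoxy}-4-[4-methoxy-3-(propan-2-yloxy)phenyl]butan-2-one; 13 (E)-4-methoxybut-3-en-2-one
Product: 16 4-{3-[2-(4-bromophenyl)ethyl]phenoxy}-3-{2-[4-methoxy-3-(propan-2-yloxy)phenyl]ethyl}phenol, via ene-dione 14 (not isolated), via cyclic aldol 15 (not isolated)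
Conditions: KOtBu (3 equiv), THF, 0 °C to rt, slow addition of 13; then aq. HCl
Reagents that add atoms: none
Why: KOtBu reversibly enolizes 12, and the enolate on the aryloxy-bearing carbon adds to the beta carbon of 13; E1cB loss of methoxide gives ene-dione 14 and forms C4–C5 of ring A. The CH between the two carbonyl systems of 14 is doubly activated, so its deprotonation gives a delocalized dienolate in which the former alkene can rotate into the cis arrangement that ring closure needs. The enolate of the methyl ketone then attacks the original carbonyl (C2–C3) in a 6-(enolendo)-exo-trig aldol to give 15; the mode is enolendo, not enolexo, because both enolate carbons become ring atoms. E1cB dehydration to the 4H-cyclohexa-2,5-dienone and tautomerization give the phenol irreversibly, so aromatization drives the sequence. The closest known reaction type is a Robinson annulation run at the phenol oxidation level, a base-mediated Michael–aldol benzannulation of a ketone with a beta-alkoxy enone; in atom count it is a 4 + 2 union (two ring carbons from 12, four from 13), not 3 + 3. No stereocentre remains, since the sp3 centres of 14 and 15 are erased on aromatization. Two selectivities are needed: enolization toward the aryloxy side, secured by the inductive acidification of that CH2 under equilibrating base, and aldol closure from the methyl group, favoured by the less hindered primary enolate and by the inductively activated alpha-aryloxy carbonyl as acceptor. Slow addition of 13 to the enolate should limit base-induced self-condensation of the enone.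

Step 9
Reactants: 16 4-{3-[2-(4-bromophenyl)ethyl]phenoxy}-3-{2-[4-methoxy-3-(propan-2-yloxy)phenyl]ethyl}phenol
Product: 17 1-{3-[2-(4-bromophenyl)ethyl]phenoxy}-4-methoxy-2-{2-[4-methoxy-3-(propan-2-yloxy)phenyl]ethyl}benzene
Conditions: MeI, K2CO3, DMF, rt
Reagents that add atoms: iodomethane, CI
Why: Williamson O-methylation of the only free phenol; it masks the ring A oxygen so that ring B alone can act as the nucleophile in the macrocyclization.

Step 10
Reactants: 17 1-{3-[2-(4-bromophenyl)ethyl]phenoxy}-4-methoxy-2-{2-[4-methoxy-3-(propan-2-yloxy)phenyl]ethyl}benzene
Product: 18 5-[2-(2-{3-[2-(4-bromophenyl)ethyl]phenoxy}-5-methoxyphenyl)ethyl]-2-methoxyphenol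
Conditions: BCl3, CH2Cl2, −78 to 0 °C; then H2O
Reagents that add atoms: none
Why: Lewis acid ether cleavage: at low temperature BCl3 should remove only the secondary isopropyl group, which can leave with carbocation character, while methyl ethers, diaryl ethers and the C–Br bond remain.

Step 11
Reactants: 18 5-[2-(2-{3-[2-(4-bromophenyl)ethyl]phenoxy}-5-methoxyphenyl)ethyl]-2-methoxyphenol
Product: 19 dihydroptychantol A dimethyl ether (the 18-membered macrocycle of 20 with OCH3 at ring A C1 and ring B C4)
Conditions: CuI (20 mol %), N,N-dimethylglycine·HCl (60 mol %), Cs2CO3, 1,4-dioxane, 100 °C, 0.002 M, slow addition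
Reagents that add atoms: none
Why: Intramolecular Ullmann diaryl ether synthesis: the caesium phenoxide of ring B binds monovalent copper, which inserts into the ring C C–Br bond and forms the C–O bond by reductive elimination; the amino acid ligand permits a moderate temperature and high dilution favours the 18-membered ring over oligomers.

Step 12
Reactants: 19 dihydroptychantol A dimethyl ether
Product: 20 dihydroptychantol A
Conditions: BBr3, CH2Cl2, −78 °C to rt; then H2O
Reagents that add atoms: none
Why: BBr3 ether cleavage (Lewis adduct, then bromide attack on the methyl carbon) should remove both methyl groups; diaryl ether bonds are not cleaved under these conditions and no other sensitive group remains.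

## Compound list

1 | (4-bromobenzyl)triphenylphosphonium bromide | [Br-].Brc1ccc(C[P+](c2ccccc2)(c2ccccc2)c2ccccc2)cc1 | starting material
2 | 3-hydroxybenzaldehyde | O=Cc1cccc(O)c1 | starting material
3 | (4-bromobenzylidene)triphenylphosphorane | Brc1ccc(C=P(c2ccccc2)(c2ccccc2)c2ccccc2)cc1 | intermediate (not isolated)
4 | 3-[2-(4-bromophenyl)ethenyl]phenol, E/Z mixture | Oc1cccc(C=Cc2ccc(Br)cc2)c1 | intermediate
5 | 3-[2-(4-bromophenyl)ethyl]phenol | Oc1cccc(CCc2ccc(Br)cc2)c1 | intermediate
6 | isovanillin (3-hydroxy-4-methoxybenzaldehyde) | COc1ccc(C=O)cc1O | starting material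
7 | 4-methoxy-3-(propan-2-yloxy)benzaldehyde | COc1ccc(C=O)cc1OC(C)C | intermediate
8 | (E)-N-methoxy-3-[4-methoxy-3-(propan-2-yloxy)phenyl]-N-methylprop-2-enamide | CON(C)C(=O)/C=C/c1ccc(OC)c(OC(C)C)c1 | intermediate
9 | N-methoxy-3-[4-methoxy-3-(propan-2-yloxy)phenyl]-N-methylpropanamide | CON(C)C(=O)CCc1ccc(OC)c(OC(C)C)c1 | intermediate
10 | lithium 1-chloro-2-[methoxy(methyl)amino]-4-[4-methoxy-3-(propan-2-yloxy)phenyl]butan-2-olate, racemic | [Li+].[O-]C(CCl)(CCc1ccc(OC)c(OC(C)C)c1)N(C)OC | intermediate (not isolated)
11 | 1-chloro-4-[4-methoxy-3-(propan-2-yloxy)phenyl]butan-2-one | ClCC(=O)CCc1ccc(OC)c(OC(C)C)c1 | intermediate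
12 | 1-{3-[2-(4-bromophenyl)ethyl]phenoxy}-4-[4-methoxy-3-(propan-2-yloxy)phenyl]butan-2-one | Brc1ccc(cc1)CCc1cccc(c1)OCC(=O)CCc1ccc(OC)c(OC(C)C)c1 | intermediate
13 | (E)-4-methoxybut-3-en-2-one | CO/C=C/C(C)=O | starting material
14 | (E)-5-{3-[2-(4-bromophenyl)ethyl]phenoxy}-8-[4-methoxy-3-(propan-2-yloxy)phenyl]oct-3-ene-2,6-dione, racemic | CC(=O)/C=C/C(Oc1cccc(CCc2ccc(Br)cc2)c1)C(=O)CCc1ccc(OC)c(OC(C)C)c1 | intermediate (not isolated)
15 | 4-{3-[2-(4-bromophenyl)ethyl]phenoxy}-5-hydroxy-5-{2-[4-methoxy-3-(propan-2-yloxy)phenyl]ethyl}cyclohex-2-en-1-one, diastereomer mixture | O=C1C=CC(Oc2cccc(CCc3ccc(Br)cc3)c2)C(O)(CCc2ccc(OC)c(OC(C)C)c2)C1 | intermediate (not isolated)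
16 | 4-{3-[2-(4-bromophenyl)ethyl]phenoxy}-3-{2-[4-methoxy-3-(propan-2-yloxy)phenyl]ethyl}phenol | Oc1ccc(Oc2cccc(c2)CCc2ccc(Br)cc2)c(c1)CCc1ccc(OC)c(OC(C)C)c1 | intermediate
17 | 1-{3-[2-(4-bromophenyl)ethyl]phenoxy}-4-methoxy-2-{2-[4-methoxy-3-(propan-2-yloxy)phenyl]ethyl}benzene | COc1ccc(Oc2cccc(c2)CCc2ccc(Br)cc2)c(c1)CCc1ccc(OC)c(OC(C)C)c1 | intermediate
18 | 5-[2-(2-{3-[2-(4-bromophenyl)ethyl]phenoxy}-5-methoxyphenyl)ethyl]-2-methoxyphenol | COc1ccc(Oc2cccc(c2)CCc2ccc(Br)cc2)c(c1)CCc1ccc(OC)c(O)c1 | intermediate
19 | dihydroptychantol A dimethyl ether | COc1ccc2c(c1)CCc1ccc(OC)c(c1)Oc1ccc(cc1)CCc1cccc(c1)O2 | intermediate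
20 | dihydroptychantol A | Oc1ccc2c(c1)CCc1ccc(O)c(c1)Oc1ccc(cc1)CCc1cccc(c1)O2 | target

## Step count and least certain steps

Total: 12 steps. Longest linear sequence: 10 steps (steps 3 to 12, from 6); steps 1 and 2 form the shorter branch.

Step 8 (key step). The most likely failures are base-induced self-condensation of 13 before it meets the enolate, enolization of 12 away from the aryloxy carbon, and aldol closure from the other alpha-methylene; the last two would give isomeric phenols. The fallback sets out from 12 and returns at 16, at the cyclohexenone oxidation level. Michael addition of 12 to but-3-en-2-one under catalytic DBU in MeCN should give 5-{3-[2-(4-bromophenyl)ethyl]phenoxy}-8-[4-methoxy-3-(propan-2-yloxy)phenyl]octane-2,6-dione F1. Pyrrolidine and acetic acid would then form the enamine of the methyl ketone on its methyl side and close the ring to 4-{3-[2-(4-bromophenyl)ethyl]phenoxy}-3-{2-[4-methoxy-3-(propan-2-yloxy)phenyl]ethyl}cyclohex-2-en-1-one F2. Dehydrogenation with catalytic I2 in DMSO at 100 °C (alpha-iodination, loss of HI, tautomerization) should give 16.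

Step 11. The most likely failures are intermolecular etherification outrunning closure of the 18-membered ring, and protodebromination of the unactivated bromide at the temperature that the hindered, chelating ortho-methoxy phenoxide requires. The fallback sets out from 17 and returns at 19 by an oxidative copper coupling at room temperature. Miyaura borylation (B2pin2, Pd(dppf)Cl2, KOAc, dioxane, 80 °C) should give 2-{4-[2-(3-{4-methoxy-2-[2-(4-methoxy-3-(propan-2-yloxy)phenyl)ethyl]phenoxy}phenyl)ethyl]phenyl}-4,4,5,5-tetramethyl-1,3,2-dioxaborolane F3. BCl3 in CH2Cl2 followed by water would cleave both the isopropyl ether and the pinacol ester to give {4-[2-(3-{2-[2-(3-hydroxy-4-methoxyphenyl)ethyl]-4-methoxyphenoxy}phenyl)ethyl]phenyl}boronic acid F4. Chan–Evans–Lam coupling (Cu(OAc)2, pyridine, 4 Å sieves, CH2Cl2, air, rt, high dilution) should then close the ring to 19.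

Step 6. The most likely failures are alpha-elimination of the carbenoid before it adds, and collapse of the tetrahedral adduct in the flask followed by a second addition. The fallback sets out from 9 (and uses 5) and returns at 12 without any halomethyl ketone. DIBAL-H in THF at −78 °C should reduce 9 to 3-[4-methoxy-3-(propan-2-yloxy)phenyl]propanal F5. Corey–Chaykovsky epoxidation (trimethylsulfonium iodide, NaH, DMSO/THF) would give 2-{2-[4-methoxy-3-(propan-2-yloxy)phenyl]ethyl}oxirane F6. Opening of F6 at its terminal carbon by the phenoxide of 5 (Cs2CO3, DMF, 90 °C) would give 1-{3-[2-(4-bromophenyl)ethyl]phenoxy}-4-[4-methoxy-3-(propan-2-yloxy)phenyl]butan-2-ol F7. Oxidation with Dess–Martin periodinane in CH2Cl2 should then give 12.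

## Further compounds

F1 | step 8 | 5-{3-[2-(4-bromophenyl)ethyl]phenoxy}-8-[4-methoxy-3-(propan-2-yloxy)phenyl]octane-2,6-dione, racemic | CC(=O)CCC(Oc1cccc(CCc2ccc(Br)cc2)c1)C(=O)CCc1ccc(OC)c(OC(C)C)c1
F2 | step 8 | 4-{3-[2-(4-bromophenyl)ethyl]phenoxy}-3-{2-[4-methoxy-3-(propan-2-yloxy)phenyl]ethyl}cyclohex-2-en-1-one, racemic | O=C1C=C(CCc2ccc(OC)c(OC(C)C)c2)C(Oc2cccc(CCc3ccc(Br)cc3)c2)CC1
F3 | step 11 | 2-{4-[2-(3-{4-methoxy-2-[2-(4-methoxy-3-(propan-2-yloxy)phenyl)ethyl]phenoxy}phenyl)ethyl]phenyl}-4,4,5,5-tetramethyl-1,3,2-dioxaborolane | COc1ccc(Oc2cccc(c2)CCc2ccc(cc2)B2OC(C)(C)C(C)(C)O2)c(c1)CCc1ccc(OC)c(OC(C)C)c1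
F4 | step 11 | {4-[2-(3-{2-[2-(3-hydroxy-4-methoxyphenyl)ethyl]-4-methoxyphenoxy}phenyl)ethyl]phenyl}boronic acid | COc1ccc(Oc2cccc(c2)CCc2ccc(cc2)B(O)O)c(c1)CCc1ccc(OC)c(O)c1
F5 | step 6 | 3-[4-methoxy-3-(propan-2-yloxy)phenyl]propanal | O=CCCc1ccc(OC)c(OC(C)C)c1
F6 | step 6 | 2-{2-[4-methoxy-3-(propan-2-yloxy)phenyl]ethyl}oxirane, racemic | C1OC1CCc1ccc(OC)c(OC(C)C)c1
F7 | step 6 | 1-{3-[2-(4-bromophenyl)ethyl]phenoxy}-4-[4-methoxy-3-(propan-2-yloxy)phenyl]butan-2-ol, racemic | OC(COc1cccc(CCc2ccc(Br)cc2)c1)CCc1ccc(OC)c(OC(C)C)c1
A1 | alternative 1 | macrocyclic (E)-stilbene, dimethyl ether | COc1ccc2c(c1)CCc1ccc(OC)c(c1)Oc1ccc(cc1)/C=C/c1cccc(c1)O2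
A2 | alternative 1 | 19-membered macrocyclic dibenzyl sulfone, dimethyl ether | COc1ccc2c(c1)CCc1ccc(OC)c(c1)Oc1ccc(cc1)CS(=O)(=O)Cc1cccc(c1)O2
A3 | alternative 2 | racemic macrocyclic nitro compound with the ring B phenol free | COc1ccc2c(c1)C([N+](=O)[O-])Cc1ccc(O)c(c1)Oc1ccc(cc1)CCc1cccc(c1)O2
A4 | alternative 2 | open-chain precursor with ring A nitromethyl, ring B acetoxymethyl and ring B tert-butyldimethylsilyl ether | COc1ccc(Oc2cccc(CCc3ccc(Oc4cc(COC(C)=O)ccc4O[Si](C)(C)C(C)(C)C)cc3)c2)c(C[N+](=O)[O-])c1
A5 | alternative 2 | para-quinone methide of ring B derived from A4 | COc1ccc(Oc2cccc(CCc3ccc(OC4=CC(=C)C=CC4=O)cc3)c2)c(C[N+](=O)[O-])c1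
A6 | alternative 3 | halogenated macrocycle with the ring B hydroxyl free | COc1ccc2c(c1)CCc1cc(Br)c(O)c(c1)Oc1c(Cl)cc(cc1Cl)CCc1cccc(c1)O2
A7 | alternative 3 | open-chain bis-phenol with 3,5-dibromo-4-hydroxyphenyl ring B and 3,5-dichloro-4-hydroxyphenyl ring C | COc1ccc(Oc2cccc(CCc3cc(Cl)c(O)c(Cl)c3)c2)c(CCc2cc(Br)c(O)c(Br)c2)c1
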